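**Plan**
- Retrosynthesis: the 2'-O-methyl bond is cut first, then ring B at C1'–C2' and C5'–C6'. This leaves a chromone carrying an (E)-2-stannylvinyl group on C2 (C1', C6') and 4-chloro-2,3-dimethoxycyclobutenone (C2'–C5'), which goes back to dimethyl squarate.
- Enabling feature: ring B has oxygen on the contiguous carbons C2', C3', C4' and hydrogen on C5', C6'. That is the pattern O=C–C(OMe)=C(OMe)–CH of a dimethoxycyclobutenone joined to a CH=CH unit on chromone C2.
- Forward: ring A is bought as 3,4,5-trimethoxyphenol. Ring C (the pyranone) closes by Claisen condensation and cyclodehydration, and the C2 side chain is grown by SeO2 oxidation, Takai iodo-olefination and stannylation.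
- Ring B is formed last by Stille coupling, 4π ring opening and 6π closure; methylation of the new 2'-hydroxyl ends the route.
- Stereochemistry: the target has no stereocentre. The E geometry of the stannane comes from the Takai olefination and only serves the coupling; the sp3 centres of the cyclobutenone intermediates are racemic and vanish on aromatisation.

Key step: step 9

Remark on the chemistry: the chlorocyclobutenone is assumed to ionise easily (the C2 methoxy group assists loss of chloride), so it is made under neutral, anhydrous conditions and coupled without storage.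

**Step 1**
Reactants: 1 3,4,5-trimethoxyphenol
Product: 2 1,2,3,5-tetramethoxybenzene
Conditions: MeI, K2CO3, acetone, reflux
Reagents that add atoms: iodomethane CI
Why: Williamson ether synthesis, in which the phenoxide formed with K2CO3 is methylated at the only free hydroxyl.

**Step 2**
Reactants: 2 1,2,3,5-tetramethoxybenzene
Product: 3 1-(2-hydroxy-3,4,6-trimethoxyphenyl)ethan-1-one
Conditions: AcCl, AlCl3, Et2O, 0 °C to rt; aq. HCl work-up
Reagents that add atoms: acetyl chloride CC(Cl)=O
Why: Friedel–Crafts acetylation should take the single kind of free ring position, and AlCl3 should then cleave, through a six-membered aluminium chelate, the ortho methoxy group flanked by the acetyl and another methoxy group, a known regioselective ortho-demethylation that frees the phenol destined to become O1.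

**Step 3**
Reactants: 3 1-(2-hydroxy-3,4,6-trimethoxyphenyl)ethan-1-one
Product: 5 5,7,8-trimethoxy-2-methylchromen-4-one, via diketone 4 (not isolated)
Conditions: NaH, EtOAc, THF, reflux; then AcOH, H2SO4 (cat.), 100 °C
Reagents that add atoms: ethyl acetate CCOC(C)=O
Why: Claisen condensation of the acetophenone enolate with ethyl acetate gives the aryl 1,3-diketone, and acid-catalysed cyclodehydration (phenol oxygen onto the enolised side-chain ketone) closes ring C in the classical 2-methylchromone synthesis.

**Step 4**
Reactants: 5 5,7,8-trimethoxy-2-methylchromen-4-one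
Product: 6 5,7,8-trimethoxy-4-oxo-4H-chromene-2-carbaldehyde
Conditions: SeO2, 1,4-dioxane, reflux
Reagents that add atoms: selenium dioxide O=[Se]=O
Why: Riley oxidation, in which SeO2 oxidises the 2-methyl group (the vinylogous alpha position of the pyranone carbonyl) to the aldehyde, as known for 2-methylchromones.

**Step 5**
Reactants: 6 5,7,8-trimethoxy-4-oxo-4H-chromene-2-carbaldehyde
Product: 7 2-[(E)-2-iodoethenyl]-5,7,8-trimethoxychromen-4-one
Conditions: CHI3, CrCl2, THF, 0 °C to rt
Reagents that add atoms: iodoform IC(I)I
Why: Takai olefination, in which the geminal dichromium species from CHI3 and CrCl2 adds to the aldehyde and eliminates to the E-iodoalkene, while the pyranone carbonyl should be inert to this divalent chromium reagent.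

**Step 6**
Reactants: 7 2-[(E)-2-iodoethenyl]-5,7,8-trimethoxychromen-4-one
Product: 8 5,7,8-trimethoxy-2-[(E)-2-(tributylstannyl)ethenyl]chromen-4-one
Conditions: (Bu3Sn)2, Pd(PPh3)4 (5 mol %), toluene, 80 °C; purification on Et3N-deactivated silica
Reagents that add atoms: hexabutylditin CCCC[Sn](CCCC)(CCCC)[Sn](CCCC)(CCCC)CCCC
Why: Palladium-catalysed stannylation of an alkenyl iodide with a distannane (oxidative addition of zerovalent palladium into C–I, transmetallation, reductive elimination) should give the vinylstannane with the E geometry retained.

**Step 7**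
Reactants: 9 dimethyl squarate (3,4-dimethoxycyclobut-3-ene-1,2-dione)
Product: 10 4-hydroxy-2,3-dimethoxycyclobut-2-en-1-one (racemic)
Conditions: LiAlH(OtBu)3, THF, −78 °C; pH 7 buffer work-up
Reagents that add atoms: none
Why: Chemoselective 1,2-reduction, in which the bulky hydride adds once to a squarate carbonyl and stops because the remaining carbonyl is a deactivated vinylogous ester; the new centre is racemic and is erased later.

**Step 8**
Reactants: 10 4-hydroxy-2,3-dimethoxycyclobut-2-en-1-one
Product: 11 4-chloro-2,3-dimethoxycyclobut-2-en-1-one (racemic)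
Conditions: 1-chloro-N,N,2-trimethylprop-1-en-1-amine, CH2Cl2, 0 °C; used directly
Reagents that add atoms: 1-chloro-N,N,2-trimethylprop-1-en-1-amine CC(C)=C(Cl)N(C)C
Why: Deoxychlorination with the Ghosez chloroenamine, in which the alkoxyiminium chloride collapses to the alkyl chloride and a neutral amide, so no acid is present to trigger loss of methanol to the semisquarate.

**Step 9**
Reactants: 8 5,7,8-trimethoxy-2-[(E)-2-(tributylstannyl)ethenyl]chromen-4-one; 11 4-chloro-2,3-dimethoxycyclobut-2-en-1-one
Product: 15 2-(2-hydroxy-3,4-dimethoxyphenyl)-5,7,8-trimethoxychromen-4-one, via alkenylcyclobutenone 12 (not isolated), via dienylketene 13 (not isolated), via cyclohexadienone 14 (not isolated)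
Conditions: (PhCN)2PdCl2 (5 mol %), tri(2-furyl)phosphine (10 mol %), 1,4-dioxane, 50 °C, then 100 °C
Reagents that add atoms: none
Why: Zerovalent palladium, formed in situ from (PhCN)2PdCl2, inserts into the allylic C4–Cl bond of 11, the alkenyl group is transferred from tin, and reductive elimination at the former chloride carbon makes C5'–C6' and gives 12. On warming, 12 opens by conrotatory 4π electrocyclic cleavage of its C1–C4 bond to dienylketene 13, which closes ring B by thermal disrotatory 6π electrocyclisation between the ketene carbon and the chromone-bearing alkene carbon (C2'–C1') to give dienone 14, and enolisation delivers phenol 15. The closest known reaction type is the palladium-catalysed cross-coupling of 4-chloro-2-cyclobutenones with alkenylstannanes followed by thermal ring expansion to phenols. No stereocentre survives, since the sp3 carbons of 12 and 14 are racemic and are erased on aromatisation. The step needs C–C bond formation at the CH terminus of the oxocyclobutenyl palladium intermediate and not at the methoxy-bearing terminus (which would lead to the 2-hydroxy-4,5-dimethoxyphenyl isomer); the lower substitution of that carbon and the conjugation of the resulting enone should secure this. It also needs the alkenyl group to turn inward on ring opening, and because the opening is reversible while 6π closure and aromatisation are not, the outward-rotated ketene should return to 12 and the material drain through 13.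

**Step 10**
Reactants: 15 2-(2-hydroxy-3,4-dimethoxyphenyl)-5,7,8-trimethoxychromen-4-one
Product: 16 2',3',4',5,7,8-hexamethoxyflavone
Conditions: MeI, K2CO3, acetone, reflux
Reagents that add atoms: iodomethane CI
Why: Williamson ether synthesis on the only free phenol completes the hexamethoxy pattern.

**Compound list**
1 | 3,4,5-trimethoxyphenol | COc1cc(O)cc(OC)c1OC | starting material
2 | 1,2,3,5-tetramethoxybenzene | COc1cc(OC)cc(OC)c1OC | intermediate
3 | 1-(2-hydroxy-3,4,6-trimethoxyphenyl)ethan-1-one | CC(=O)c1c(O)c(OC)c(OC)cc1OC | intermediate
4 | 1-(2-hydroxy-3,4,6-trimethoxyphenyl)butane-1,3-dione | CC(=O)CC(=O)c1c(O)c(OC)c(OC)cc1OC | intermediate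
5 | 5,7,8-trimethoxy-2-methylchromen-4-one | Cc1cc(=O)c2c(OC)cc(OC)c(OC)c2o1 | intermediate
6 | 5,7,8-trimethoxy-4-oxo-4H-chromene-2-carbaldehyde | O=Cc1cc(=O)c2c(OC)cc(OC)c(OC)c2o1 | intermediate
7 | 2-[(E)-2-iodoethenyl]-5,7,8-trimethoxychromen-4-one | I/C=C/c1cc(=O)c2c(OC)cc(OC)c(OC)c2o1 | intermediate
8 | 5,7,8-trimethoxy-2-[(E)-2-(tributylstannyl)ethenyl]chromen-4-one | CCCC[Sn](CCCC)(CCCC)/C=C/c1cc(=O)c2c(OC)cc(OC)c(OC)c2o1 | intermediate
9 | dimethyl squarate (3,4-dimethoxycyclobut-3-ene-1,2-dione) | COC1=C(OC)C(=O)C1=O | starting material
10 | 4-hydroxy-2,3-dimethoxycyclobut-2-en-1-one (racemic) | COC1=C(OC)C(O)C1=O | intermediate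
11 | 4-chloro-2,3-dimethoxycyclobut-2-en-1-one (racemic) | COC1=C(OC)C(Cl)C1=O | intermediate
12 | 2-[(E)-2-(2,3-dimethoxy-4-oxocyclobut-2-en-1-yl)ethenyl]-5,7,8-trimethoxychromen-4-one (racemic) | COC1=C(OC)C(/C=C/c2cc(=O)c3c(OC)cc(OC)c(OC)c3o2)C1=O | intermediate
13 | (3E,5E)-2,3-dimethoxy-6-(5,7,8-trimethoxy-4-oxo-4H-chromen-2-yl)hexa-1,3,5-trien-1-one (ketene and alkenyl groups cis across C3=C4) | O=C=C(OC)/C(OC)=C\C=C\c1cc(=O)c2c(OC)cc(OC)c(OC)c2o1 | intermediate
14 | 2-(3,4-dimethoxy-2-oxocyclohexa-3,5-dien-1-yl)-5,7,8-trimethoxychromen-4-one (racemic) | O=C1C(OC)=C(OC)C=CC1c1cc(=O)c2c(OC)cc(OC)c(OC)c2o1 | intermediate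
15 | 2-(2-hydroxy-3,4-dimethoxyphenyl)-5,7,8-trimethoxychromen-4-one | COc1ccc(-c2cc(=O)c3c(OC)cc(OC)c(OC)c3o2)c(O)c1OC | intermediate
16 | 2',3',4',5,7,8-hexamethoxyflavone | COc1ccc(-c2cc(=O)c3c(OC)cc(OC)c(OC)c3o2)c(OC)c1OC | target

**Step count**
Total: 10 steps. Longest linear sequence: 8 steps (steps 1–6, 9, 10); steps 7 and 8 form the two-step squarate branch that joins at step 9.

**Steps most likely to fail**

Step 8. The C4–Cl bond may ionise with help from the C2 methoxy group, after which chloride attack on the O-methyl group or adventitious hydrolysis would turn the material into the semisquarate before it can be coupled. The fallback sets out from 10 and replaces the chloride by a poorer nucleofuge. Acetylation (Ac2O, pyridine, DMAP cat., CH2Cl2, 0 °C) should give 2,3-dimethoxy-4-oxocyclobut-2-en-1-yl acetate F1, which should tolerate isolation. F1 is then coupled with 8 under allylic acetate Stille conditions (Pd(dba)2, LiCl, DMF, 50 °C, then 100 °C), so that the oxocyclobutenyl palladium species exists only in catalytic amounts. The same cascade through 12, 13 and 14 brings the route back at 15.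

Step 9. Transmetallation from the electron-poor, chromone-conjugated vinylstannane may be slow, giving the palladium intermediate time to decompose by loss of a methyl group. Bond formation at the methoxy-bearing allyl terminus would channel material to the regioisomeric phenol. Outward rotation on ring opening may also lead to ketene side reactions faster than return to 12. The fallback sets out from 3 and builds ring B from an aldehyde instead of squarate. Claisen–Schmidt condensation of 3 with 2,3,4-trimethoxybenzaldehyde (KOH, EtOH, rt) should give (E)-1-(2-hydroxy-3,4,6-trimethoxyphenyl)-3-(2,3,4-trimethoxyphenyl)prop-2-en-1-one F2. Oxidative cyclisation of F2 (I2 cat., DMSO, 130 °C) comes back to the route at 16.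

Step 6. The vinyl iodide may cross-couple with the vinylstannane already formed (diene formation), and the product may undergo protodestannylation during purification. The fallback sets out from 6 and avoids palladium. (Dibromomethyl)tributylstannane F3 is made from Bu3SnCl, CH2Br2 and LDA (THF, −78 °C). Chromium-mediated stannyl olefination of 6 with F3 (Hodgson olefination; CrCl2, LiI, THF/DMF, rt) should give the E-vinylstannane in one operation, coming back to the route at 8.

**Further compounds**
F1 | step 8 | 2,3-dimethoxy-4-oxocyclobut-2-en-1-yl acetate (racemic) | CC(=O)OC1C(OC)=C(OC)C1=O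
F2 | step 9 | (E)-1-(2-hydroxy-3,4,6-trimethoxyphenyl)-3-(2,3,4-trimethoxyphenyl)prop-2-en-1-one | COc1ccc(/C=C/C(=O)c2c(O)c(OC)c(OC)cc2OC)c(OC)c1OC
F3 | step 6 | (dibromomethyl)tributylstannane | CCCC[Sn](CCCC)(CCCC)C(Br)Br
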